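**Retrosynthetic overview**
- The target comes from its hexabenzyl ether by hydrogenolysis. The pyranone ring C is opened at O1–C2 to a 2'-hydroxy-α-benzyloxychalcone.
- Feature carrying the strategy: in ring A, C4a (bearing the C4 carbonyl) and C8a (bearing O1) are neighbouring carbons, with the C5 oxygen beside C4a and the C7 oxygen meta to it. This acyl/oxygen pair is what 3,5-bis(benzyloxy)benzyne gives when it inserts into the C(=O)–OH bond of an α-benzyloxycinnamic acid, so O1–C8a and C4–C4a are disconnected together.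
- The acid comes from the dihydrobenzofuran-5-carbaldehyde and methyl 2-(benzyloxy)acetate (aldol, elimination, saponification). The aldehyde comes from the 5-bromide.
- The dihydrobenzofuran (C2–C3 bond, both stereocentres) comes from an aryl diazoacetate by enantioselective dirhodium-carbenoid C–H insertion, followed by epimerisation at C3 to trans.
- Ring order: dihydrobenzofuran ring first; ring A attached without ring closure in the key step; ring C closed last.

Key step: step 16

Remark on the chemistry: 2-(benzyloxy)phenol, 4-(benzyloxy)-3-methoxybenzyl alcohol, ethyl diazoacetate, methyl 2-(benzyloxy)acetate and 3,5-bis(benzyloxy)phenol are taken as purchased. The (S)-tert-leucinate dirhodium catalyst of step 6 is assumed to deliver the 2R configuration; if the insertion proves to favour 2S, the mirror-image catalyst from D-tert-leucine is used with no other change.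

**Route**

Step 1
Reactants: 1 2-(benzyloxy)phenol
Product: 2 2-(benzyloxy)-4-bromophenol
Conditions: NBS (1.0 equiv), MeCN, 0 °C
Reagents that add atoms: N-bromosuccinimide, O=C1CCC(=O)N1Br
Why: Electrophilic aromatic bromination should go para to the free hydroxyl, the strongest donor on the ring, as it does for guaiacol; any isomer is removed by chromatography.

Step 2
Reactants: 2 2-(benzyloxy)-4-bromophenol
Product: 3 2-(benzyloxy)-4-bromo-6-iodophenol
Conditions: NIS (1.05 equiv), TsOH·H2O (10 mol%), MeCN, rt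
Reagents that add atoms: N-iodosuccinimide, O=C1CCC(=O)N1I
Why: With the para position blocked, acid-activated NIS should iodinate the one remaining position ortho to the hydroxyl (electrophilic aromatic iodination of a para-substituted phenol).

Step 3
Reactants: 4 4-(benzyloxy)-3-methoxybenzyl alcohol
Product: 5 4-(benzyloxy)-3-methoxybenzyl chloride
Conditions: SOCl2 (1.2 equiv), CH2Cl2, 0 °C; evaporate and use crude
Reagents that add atoms: thionyl chloride, O=S(Cl)Cl
Why: Chlorodehydroxylation of an electron-rich benzylic alcohol with thionyl chloride is fast and clean, and the labile chloride is used without purification.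

Step 4
Reactants: 3 2-(benzyloxy)-4-bromo-6-iodophenol; 5 4-(benzyloxy)-3-methoxybenzyl chloride
Product: 6 1-(benzyloxy)-2-[(4-benzyloxy-3-methoxybenzyl)oxy]-5-bromo-3-iodobenzene
Conditions: K2CO3, NaI (cat.), DMF, 50 °C
Reagents that add atoms: none
Why: Williamson ether synthesis, the phenoxide displacing the reactive benzylic chloride by SN2 with iodide catalysis.

Step 5
Reactants: 6 1-(benzyloxy)-2-[(4-benzyloxy-3-methoxybenzyl)oxy]-5-bromo-3-iodobenzene; 7 ethyl diazoacetate
Product: 8 ethyl 2-{3-(benzyloxy)-2-[(4-benzyloxy-3-methoxybenzyl)oxy]-5-bromophenyl}-2-diazoacetate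
Conditions: Pd(PPh3)4 (5 mol%), Ag2CO3 (0.5 equiv), Et3N (1.3 equiv), toluene, rt, dark
Reagents that add atoms: none
Why: Palladium-catalysed cross-coupling of an aryl iodide with a diazo ester: zerovalent palladium inserts into C–I (C–Br is inert at room temperature with this catalyst), the silver/amine base delivers the diazoacetate carbon to palladium, and reductive elimination gives the aryl diazoacetate with the diazo group intact.

Step 6
Reactants: 8 ethyl 2-{3-(benzyloxy)-2-[(4-benzyloxy-3-methoxybenzyl)oxy]-5-bromophenyl}-2-diazoacetate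
Product: 9 ethyl (2R,3S)-7-(benzyloxy)-2-(4-benzyloxy-3-methoxyphenyl)-5-bromo-2,3-dihydrobenzofuran-3-carboxylate (cis)
Conditions: dirhodium tetrakis[N-phthaloyl-(S)-tert-leucinate], Rh2(S-PTTL)4 (1 mol%), toluene, −60 °C, slow addition of 8
Reagents that add atoms: none
Why: Intramolecular 1,5 C–H insertion of the dirhodium carbenoid into the benzylic O–CH2 bond (activated by the ether oxygen and the electron-rich aryl) forms C2–C3 and should give the cis ester kinetically, while the chiral carboxylate ligands select the enantiotopic hydrogen so that C2 is set as R and C3 provisionally as S.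

Step 7
Reactants: 9 ethyl (2R,3S)-7-(benzyloxy)-2-(4-benzyloxy-3-methoxyphenyl)-5-bromo-2,3-dihydrobenzofuran-3-carboxylate
Product: 10 ethyl (2R,3R)-7-(benzyloxy)-2-(4-benzyloxy-3-methoxyphenyl)-5-bromo-2,3-dihydrobenzofuran-3-carboxylate (trans)
Conditions: NaOEt (0.3 equiv), EtOH/THF, rt
Reagents that add atoms: none
Why: Base-mediated epimerisation at the ester α-carbon C3 through the enolate relieves the cis interaction of aryl and ester and leaves C2 untouched, so the trans ester should dominate at equilibrium and the C3 configuration of the target is fixed here.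

Step 8
Reactants: 10 ethyl (2R,3R)-7-(benzyloxy)-2-(4-benzyloxy-3-methoxyphenyl)-5-bromo-2,3-dihydrobenzofuran-3-carboxylate
Product: 11 [(2R,3S)-7-(benzyloxy)-2-(4-benzyloxy-3-methoxyphenyl)-5-bromo-2,3-dihydrobenzofuran-3-yl]methanol (trans)
Conditions: iBu2AlH (2.5 equiv), CH2Cl2, −78 to 0 °C; aq. potassium sodium tartrate work-up
Reagents that add atoms: none
Why: Hydride reduction of the ester to the primary alcohol leaves the aryl bromide and benzyl ethers alone; the C3 descriptor changes from R to S only through the priority rules, not through any change in space.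

Step 9
Reactants: 11 [(2R,3S)-7-(benzyloxy)-2-(4-benzyloxy-3-methoxyphenyl)-5-bromo-2,3-dihydrobenzofuran-3-yl]methanol
Product: 12 (2R,3S)-7-(benzyloxy)-3-[(benzyloxy)methyl]-2-(4-benzyloxy-3-methoxyphenyl)-5-bromo-2,3-dihydrobenzofuran
Conditions: NaH (1.5 equiv), BnBr (1.3 equiv), nBu4NI (cat.), THF/DMF, 0 °C to rt
Reagents that add atoms: benzyl bromide, BrCc1ccccc1
Why: Williamson benzylation of the primary alkoxide gives an ether that withstands organolithium, hot fluoride and hot DMSO in the later steps.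

Step 10
Reactants: 12 (2R,3S)-7-(benzyloxy)-3-[(benzyloxy)methyl]-2-(4-benzyloxy-3-methoxyphenyl)-5-bromo-2,3-dihydrobenzofuran
Product: 14 (2R,3S)-7-(benzyloxy)-3-[(benzyloxy)methyl]-2-(4-benzyloxy-3-methoxyphenyl)-2,3-dihydrobenzofuran-5-carbaldehyde, via aryllithium 13 (not isolated)
Conditions: n-BuLi (1.1 equiv), THF, −78 °C; DMF (3 equiv), −78 to 0 °C; H2O
Reagents that add atoms: N,N-dimethylformamide, CN(C)C=O
Why: Bromine–lithium exchange is much faster at −78 °C than any deprotonation of the benzylic positions, and formylation of the aryllithium with DMF gives the aldehyde on hydrolysis of the hemiaminal.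

Step 11
Reactants: 14 (2R,3S)-7-(benzyloxy)-3-[(benzyloxy)methyl]-2-(4-benzyloxy-3-methoxyphenyl)-2,3-dihydrobenzofuran-5-carbaldehyde; 15 methyl 2-(benzyloxy)acetate
Product: 16 methyl 2-(benzyloxy)-3-hydroxy-3-[(2R,3S)-7-(benzyloxy)-3-[(benzyloxy)methyl]-2-(4-benzyloxy-3-methoxyphenyl)-2,3-dihydrobenzofuran-5-yl]propanoate (diastereomer mixture at the two new carbons)
Conditions: LiN(iPr)2 (1.2 equiv), 15 (1.3 equiv), THF, −78 °C; then 14; H2O quench
Reagents that add atoms: none
Why: Aldol addition of the lithium enolate of the α-benzyloxy ester to the non-enolisable aryl aldehyde; the configuration of the two new carbons is irrelevant because both become sp2 in the next step.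

Step 12
Reactants: 16 methyl 2-(benzyloxy)-3-hydroxy-3-[(2R,3S)-7-(benzyloxy)-3-[(benzyloxy)methyl]-2-(4-benzyloxy-3-methoxyphenyl)-2,3-dihydrobenzofuran-5-yl]propanoate
Product: 18 methyl (Z)-2-(benzyloxy)-3-[(2R,3S)-7-(benzyloxy)-3-[(benzyloxy)methyl]-2-(4-benzyloxy-3-methoxyphenyl)-2,3-dihydrobenzofuran-5-yl]acrylate, via mesylate 17 (not isolated)
Conditions: MsCl (1.5 equiv), Et3N (3 equiv), CH2Cl2, 0 °C; then DBU (3 equiv), rt
Reagents that add atoms: none
Why: Mesylation followed by E1cB elimination through the ester enolate should give mainly the Z alkene (aryl trans to the ester), and either geometry serves the later cyclisation.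

Step 13
Reactants: 18 methyl (Z)-2-(benzyloxy)-3-[(2R,3S)-7-(benzyloxy)-3-[(benzyloxy)methyl]-2-(4-benzyloxy-3-methoxyphenyl)-2,3-dihydrobenzofuran-5-yl]acrylate
Product: 19 (Z)-2-(benzyloxy)-3-[(2R,3S)-7-(benzyloxy)-3-[(benzyloxy)methyl]-2-(4-benzyloxy-3-methoxyphenyl)-2,3-dihydrobenzofuran-5-yl]acrylic acid
Conditions: LiOH·H2O (3 equiv), THF/MeOH/H2O, 40 °C; then cold 1 M HCl to pH 3
Reagents that add atoms: lithium hydroxide, [Li+].[OH-]
Why: Saponification of the methyl ester; brief cold acidification spares the acid-sensitive enol ether and the benzylic ring ether.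

Step 14
Reactants: 20 3,5-bis(benzyloxy)phenol
Product: 21 2-bromo-3,5-bis(benzyloxy)phenol
Conditions: NBS (1.0 equiv), CH2Cl2, −78 to −40 °C
Reagents that add atoms: N-bromosuccinimide, O=C1CCC(=O)N1Br
Why: Low-temperature bromination in a non-polar solvent should favour the position ortho to the hydroxyl (two equivalent sites, hydrogen-bond assisted delivery), as with 3,5-dimethoxyphenol; the 4-bromo isomer is removed by chromatography.

Step 15
Reactants: 21 2-bromo-3,5-bis(benzyloxy)phenol
Product: 24 3,5-bis(benzyloxy)-2-(trimethylsilyl)phenyl trifluoromethanesulfonate, via aryl trimethylsilyl ether 22 (not isolated), via lithium 2-silylphenoxide 23 (not isolated)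
Conditions: (Me3Si)2NH, THF, 70 °C, then evaporate; n-BuLi (1.1 equiv), THF, −78 °C; Tf2O (1.2 equiv), −78 °C to rt
Reagents that add atoms: hexamethyldisilazane, C[Si](C)(C)N[Si](C)(C)C; trifluoromethanesulfonic anhydride, O=S(=O)(OS(=O)(=O)C(F)(F)F)C(F)(F)F
Why: O-silylation, bromine–lithium exchange and the retro-Brook 1,3 O-to-C silyl shift put silicon on the carbon between the oxygen and the benzyloxy group, and triflation of the resulting phenoxide completes the standard ortho-silylaryl triflate aryne precursor.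

Step 16
Reactants: 19 (Z)-2-(benzyloxy)-3-[(2R,3S)-7-(benzyloxy)-3-[(benzyloxy)methyl]-2-(4-benzyloxy-3-methoxyphenyl)-2,3-dihydrobenzofuran-5-yl]acrylic acid; 24 3,5-bis(benzyloxy)-2-(trimethylsilyl)phenyl trifluoromethanesulfonate
Product: 26 (Z)-2-(benzyloxy)-1-[2-hydroxy-4,6-bis(benzyloxy)phenyl]-3-[(2R,3S)-7-(benzyloxy)-3-[(benzyloxy)methyl]-2-(4-benzyloxy-3-methoxyphenyl)-2,3-dihydrobenzofuran-5-yl]prop-2-en-1-one, via 3,5-bis(benzyloxy)benzyne 25 (not isolated)
Conditions: 19 (1.0 equiv), 24 (1.5 equiv), CsF (4 equiv), THF, 125 °C, sealed tube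
Reagents that add atoms: none
Why: Fluoride removes silicon from 24 with loss of triflate to give aryne 25, and the caesium carboxylate of 19 adds through oxygen to the aryne carbon remote from the flanking benzyloxy group, since that is the more electrophilic end of the distorted triple bond and the resulting aryl anion sits beside the inductively withdrawing oxygen. The aryl anion then attacks the adjacent ester carbonyl to give a four-membered benzoxetene alkoxide that opens to the ortho-acylphenoxide, so the aryne is inserted into the acyl C–O bond with formation of O1–C8a and C4–C4a. The closest known reaction is the fluoride-mediated insertion of arynes into the C–O bond of aromatic and cinnamic carboxylic acids to give ortho-hydroxyaryl ketones. No ring is closed and no stereocentre is formed, and the two dihydrobenzofuran stereocentres bear no hydrogen acidic enough for fluoride, so they should pass unchanged. The step needs regioselective addition (secured by the benzyloxy group next to the triple bond), acyl transfer in preference to protonation of the aryl anion (aprotic THF at high temperature with excess CsF holding the acid proton) and no second arylation of the product phenoxide (small excess of 24, phenoxide tied to the new carbonyl). Any 3-benzyloxyflavanone formed by conjugate addition of the phenoxide to the enone is carried on with 26, because step 17 takes both to the same flavone.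

Step 17
Reactants: 26 (Z)-2-(benzyloxy)-1-[2-hydroxy-4,6-bis(benzyloxy)phenyl]-3-[(2R,3S)-7-(benzyloxy)-3-[(benzyloxy)methyl]-2-(4-benzyloxy-3-methoxyphenyl)-2,3-dihydrobenzofuran-5-yl]prop-2-en-1-one
Product: 27 3,5,7-tris(benzyloxy)-2-[(2R,3S)-7-(benzyloxy)-3-[(benzyloxy)methyl]-2-(4-benzyloxy-3-methoxyphenyl)-2,3-dihydrobenzofuran-5-yl]-4H-chromen-4-one
Conditions: I2 (10 mol%), DMSO, 120 °C
Reagents that add atoms: none
Why: Iodine-catalysed oxidative cyclisation of a 2'-hydroxychalcone: oxa-Michael closure of O1–C2 to the flavanone, α-iodination at C3 and loss of HI give the 3-benzyloxyflavone, with DMSO reoxidising iodide so that iodine turns over.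

Step 18
Reactants: 27 3,5,7-tris(benzyloxy)-2-[(2R,3S)-7-(benzyloxy)-3-[(benzyloxy)methyl]-2-(4-benzyloxy-3-methoxyphenyl)-2,3-dihydrobenzofuran-5-yl]-4H-chromen-4-one
Product: 28 2,3-dehydrosilychristin, 3,5,7-trihydroxy-2-[(2R,3S)-7-hydroxy-2-(4-hydroxy-3-methoxyphenyl)-3-(hydroxymethyl)-2,3-dihydrobenzofuran-5-yl]-4H-chromen-4-one
Conditions: H2 (1 atm), 10% palladium on carbon, THF/MeOH, rt, stopped as soon as debenzylation is complete
Reagents that add atoms: none
Why: Catalytic hydrogenolysis cleaves the five aryl benzyl ethers and the primary alkyl benzyl ether, while the flavonol double bond and the more hindered cyclic benzylic ether should survive mild, closely monitored conditions.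

**Compound list**
1 | 2-(benzyloxy)phenol | Oc1ccccc1OCc1ccccc1 | starting material
2 | 2-(benzyloxy)-4-bromophenol | Oc1ccc(Br)cc1OCc1ccccc1 | intermediate
3 | 2-(benzyloxy)-4-bromo-6-iodophenol | Oc1c(I)cc(Br)cc1OCc1ccccc1 | intermediate
4 | 4-(benzyloxy)-3-methoxybenzyl alcohol | COc1cc(CO)ccc1OCc1ccccc1 | starting material
5 | 4-(benzyloxy)-3-methoxybenzyl chloride | COc1cc(CCl)ccc1OCc1ccccc1 | intermediate
6 | 1-(benzyloxy)-2-[(4-benzyloxy-3-methoxybenzyl)oxy]-5-bromo-3-iodobenzene | COc1cc(COc2c(I)cc(Br)cc2OCc2ccccc2)ccc1OCc1ccccc1 | intermediate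
7 | ethyl diazoacetate | CCOC(=O)C=[N+]=[N-] | starting material
8 | ethyl 2-{3-(benzyloxy)-2-[(4-benzyloxy-3-methoxybenzyl)oxy]-5-bromophenyl}-2-diazoacetate | CCOC(=O)C(=[N+]=[N-])c1cc(Br)cc(OCc2ccccc2)c1OCc1ccc(OCc2ccccc2)c(OC)c1 | intermediate
9 | ethyl (2R,3S)-7-(benzyloxy)-2-(4-benzyloxy-3-methoxyphenyl)-5-bromo-2,3-dihydrobenzofuran-3-carboxylate (cis) | COc1cc([C@@H]2Oc3c(OCc4ccccc4)cc(Br)cc3[C@@H]2C(=O)OCC)ccc1OCc1ccccc1 | intermediate
10 | ethyl (2R,3R)-7-(benzyloxy)-2-(4-benzyloxy-3-methoxyphenyl)-5-bromo-2,3-dihydrobenzofuran-3-carboxylate (trans) | COc1cc([C@@H]2Oc3c(OCc4ccccc4)cc(Br)cc3[C@H]2C(=O)OCC)ccc1OCc1ccccc1 | intermediate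
11 | [(2R,3S)-7-(benzyloxy)-2-(4-benzyloxy-3-methoxyphenyl)-5-bromo-2,3-dihydrobenzofuran-3-yl]methanol (trans) | COc1cc([C@@H]2Oc3c(OCc4ccccc4)cc(Br)cc3[C@H]2CO)ccc1OCc1ccccc1 | intermediate
12 | (2R,3S)-7-(benzyloxy)-3-[(benzyloxy)methyl]-2-(4-benzyloxy-3-methoxyphenyl)-5-bromo-2,3-dihydrobenzofuran | COc1cc([C@@H]2Oc3c(OCc4ccccc4)cc(Br)cc3[C@H]2COCc2ccccc2)ccc1OCc1ccccc1 | intermediate
13 | [(2R,3S)-7-(benzyloxy)-3-[(benzyloxy)methyl]-2-(4-benzyloxy-3-methoxyphenyl)-2,3-dihydrobenzofuran-5-yl]lithium | COc1cc([C@@H]2Oc3c(OCc4ccccc4)cc([Li])cc3[C@H]2COCc2ccccc2)ccc1OCc1ccccc1 | intermediate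
14 | (2R,3S)-7-(benzyloxy)-3-[(benzyloxy)methyl]-2-(4-benzyloxy-3-methoxyphenyl)-2,3-dihydrobenzofuran-5-carbaldehyde | COc1cc([C@@H]2Oc3c(OCc4ccccc4)cc(C=O)cc3[C@H]2COCc2ccccc2)ccc1OCc1ccccc1 | intermediate
15 | methyl 2-(benzyloxy)acetate | COC(=O)COCc1ccccc1 | starting material
16 | methyl 2-(benzyloxy)-3-hydroxy-3-[(2R,3S)-7-(benzyloxy)-3-[(benzyloxy)methyl]-2-(4-benzyloxy-3-methoxyphenyl)-2,3-dihydrobenzofuran-5-yl]propanoate (diastereomer mixture) | COc1cc([C@@H]2Oc3c(OCc4ccccc4)cc(C(O)C(OCc4ccccc4)C(=O)OC)cc3[C@H]2COCc2ccccc2)ccc1OCc1ccccc1 | intermediate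
17 | methyl 2-(benzyloxy)-3-(methylsulfonyloxy)-3-[(2R,3S)-7-(benzyloxy)-3-[(benzyloxy)methyl]-2-(4-benzyloxy-3-methoxyphenyl)-2,3-dihydrobenzofuran-5-yl]propanoate (diastereomer mixture) | COc1cc([C@@H]2Oc3c(OCc4ccccc4)cc(C(OS(C)(=O)=O)C(OCc4ccccc4)C(=O)OC)cc3[C@H]2COCc2ccccc2)ccc1OCc1ccccc1 | intermediate
18 | methyl (Z)-2-(benzyloxy)-3-[(2R,3S)-7-(benzyloxy)-3-[(benzyloxy)methyl]-2-(4-benzyloxy-3-methoxyphenyl)-2,3-dihydrobenzofuran-5-yl]acrylate | COc1cc([C@@H]2Oc3c(OCc4ccccc4)cc(/C=C(\OCc4ccccc4)C(=O)OC)cc3[C@H]2COCc2ccccc2)ccc1OCc1ccccc1 | intermediate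
19 | (Z)-2-(benzyloxy)-3-[(2R,3S)-7-(benzyloxy)-3-[(benzyloxy)methyl]-2-(4-benzyloxy-3-methoxyphenyl)-2,3-dihydrobenzofuran-5-yl]acrylic acid | COc1cc([C@@H]2Oc3c(OCc4ccccc4)cc(/C=C(\OCc4ccccc4)C(=O)O)cc3[C@H]2COCc2ccccc2)ccc1OCc1ccccc1 | intermediate
20 | 3,5-bis(benzyloxy)phenol | Oc1cc(OCc2ccccc2)cc(OCc2ccccc2)c1 | starting material
21 | 2-bromo-3,5-bis(benzyloxy)phenol | Oc1cc(OCc2ccccc2)cc(OCc2ccccc2)c1Br | intermediate
22 | [2-bromo-3,5-bis(benzyloxy)phenoxy]trimethylsilane | C[Si](C)(C)Oc1cc(OCc2ccccc2)cc(OCc2ccccc2)c1Br | intermediate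
23 | lithium 3,5-bis(benzyloxy)-2-(trimethylsilyl)phenolate | [Li]Oc1cc(OCc2ccccc2)cc(OCc2ccccc2)c1[Si](C)(C)C | intermediate
24 | 3,5-bis(benzyloxy)-2-(trimethylsilyl)phenyl trifluoromethanesulfonate | C[Si](C)(C)c1c(OCc2ccccc2)cc(OCc2ccccc2)cc1OS(=O)(=O)C(F)(F)F | intermediate
25 | 3,5-bis(benzyloxy)benzyne | C1#CC(OCc2ccccc2)=CC(OCc2ccccc2)=C1 | intermediate
26 | (Z)-2-(benzyloxy)-1-[2-hydroxy-4,6-bis(benzyloxy)phenyl]-3-[(2R,3S)-7-(benzyloxy)-3-[(benzyloxy)methyl]-2-(4-benzyloxy-3-methoxyphenyl)-2,3-dihydrobenzofuran-5-yl]prop-2-en-1-one | COc1cc([C@@H]2Oc3c(OCc4ccccc4)cc(/C=C(\OCc4ccccc4)C(=O)c4c(O)cc(OCc5ccccc5)cc4OCc4ccccc4)cc3[C@H]2COCc2ccccc2)ccc1OCc1ccccc1 | intermediate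
27 | 3,5,7-tris(benzyloxy)-2-[(2R,3S)-7-(benzyloxy)-3-[(benzyloxy)methyl]-2-(4-benzyloxy-3-methoxyphenyl)-2,3-dihydrobenzofuran-5-yl]-4H-chromen-4-one | COc1cc([C@@H]2Oc3c(OCc4ccccc4)cc(-c4oc5cc(OCc6ccccc6)cc(OCc6ccccc6)c5c(=O)c4OCc4ccccc4)cc3[C@H]2COCc2ccccc2)ccc1OCc1ccccc1 | intermediate
28 | 2,3-dehydrosilychristin, 3,5,7-trihydroxy-2-[(2R,3S)-7-hydroxy-2-(4-hydroxy-3-methoxyphenyl)-3-(hydroxymethyl)-2,3-dihydrobenzofuran-5-yl]-4H-chromen-4-one | COc1cc([C@@H]2Oc3c(O)cc(-c4oc5cc(O)cc(O)c5c(=O)c4O)cc3[C@H]2CO)ccc1O | target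

**Step count**
Total: 18 steps (13 to the acid, 2 to the aryne precursor, 3 from the key step on). Longest linear sequence: 15 steps (steps 1, 2, 4 to 13, 16 to 18).

**Steps most likely to fail**

Step 16 (aryne insertion). What may go wrong: protonation of the aryl anion before acyl transfer, which stops at simple O-arylation of the carboxylate; carboxylate addition at the wrong aryne carbon; [2+2] capture of the aryne by the enol-ether double bond; or a second arylation of the product phenoxide. Fallback, setting out from bromophenol 21 and aldehyde 14 and returning at chalcone 26: 21 is treated with n-BuLi (2.2 equiv, THF, −78 °C) to give lithium 3,5-bis(benzyloxy)-2-lithiophenolate F1. This is acylated with purchased N-methoxy-N-methyl-2-(benzyloxy)acetamide to give 2-(benzyloxy)-1-[2-hydroxy-4,6-bis(benzyloxy)phenyl]ethanone F2. Claisen–Schmidt condensation of F2 with 14 (KOH, EtOH/THF, rt) then gives 26. Ring A thus enters as a preformed ketone, and the enone double bond is made by aldol condensation.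

Step 6 (enantioselective C–H insertion). What may go wrong: insufficient discrimination between the enantiotopic benzylic hydrogens, a sense of induction opposite to the one assumed, or diversion of the carbenoid onto the electron-rich guaiacyl ring. Fallback, setting out from diazo ester 8 and returning at alcohol 11: 8 is decomposed with Rh2(OAc)4 in CH2Cl2 to racemic ethyl 7-(benzyloxy)-2-(4-benzyloxy-3-methoxyphenyl)-5-bromo-2,3-dihydrobenzofuran-3-carboxylate as a cis/trans mixture F3. Equilibration with NaOEt in EtOH gives the racemic trans ester F4, and reduction with iBu2AlH gives the racemic trans alcohol F5. Preparative chromatography on a chiral stationary phase (amylose tris(3,5-dimethylphenylcarbamate), supercritical CO2/MeOH) separates 11 from its enantiomer, [(2S,3R)-7-(benzyloxy)-2-(4-benzyloxy-3-methoxyphenyl)-5-bromo-2,3-dihydrobenzofuran-3-yl]methanol F6, which is discarded.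

Step 18 (global hydrogenolysis). What may go wrong: reductive opening of the benzylic C2–O1 bond of the dihydrobenzofuran once the para-phenol is unmasked, or incomplete cleavage of the slower primary alkyl benzyl ether. Fallback, setting out from 27 and returning at target 28: Lewis-acid debenzylation with BCl3 in the presence of pentamethylbenzene as cation scavenger (CH2Cl2, −78 to −40 °C), which removes aryl and primary alkyl benzyl ethers without hydrogen or metal and forms no new intermediate.

Further compounds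
F1 | step 16 | lithium 3,5-bis(benzyloxy)-2-lithiophenolate | [Li]Oc1cc(OCc2ccccc2)cc(OCc2ccccc2)c1[Li]
F2 | step 16 | 2-(benzyloxy)-1-[2-hydroxy-4,6-bis(benzyloxy)phenyl]ethanone | O=C(COCc1ccccc1)c1c(O)cc(OCc2ccccc2)cc1OCc1ccccc1
F3 | step 6 | racemic ethyl 7-(benzyloxy)-2-(4-benzyloxy-3-methoxyphenyl)-5-bromo-2,3-dihydrobenzofuran-3-carboxylate (cis/trans mixture) | CCOC(=O)C1c2cc(Br)cc(OCc3ccccc3)c2OC1c1ccc(OCc2ccccc2)c(OC)c1
F4 | step 6 | racemic trans ethyl 7-(benzyloxy)-2-(4-benzyloxy-3-methoxyphenyl)-5-bromo-2,3-dihydrobenzofuran-3-carboxylate, (2R,3R) and (2S,3S) | COc1cc([C@@H]2Oc3c(OCc4ccccc4)cc(Br)cc3[C@H]2C(=O)OCC)ccc1OCc1ccccc1.COc1cc([C@H]2Oc3c(OCc4ccccc4)cc(Br)cc3[C@@H]2C(=O)OCC)ccc1OCc1ccccc1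
F5 | step 6 | racemic trans [7-(benzyloxy)-2-(4-benzyloxy-3-methoxyphenyl)-5-bromo-2,3-dihydrobenzofuran-3-yl]methanol, (2R,3S) and (2S,3R) | COc1cc([C@@H]2Oc3c(OCc4ccccc4)cc(Br)cc3[C@H]2CO)ccc1OCc1ccccc1.COc1cc([C@H]2Oc3c(OCc4ccccc4)cc(Br)cc3[C@@H]2CO)ccc1OCc1ccccc1
F6 | step 6 | [(2S,3R)-7-(benzyloxy)-2-(4-benzyloxy-3-methoxyphenyl)-5-bromo-2,3-dihydrobenzofuran-3-yl]methanol | COc1cc([C@H]2Oc3c(OCc4ccccc4)cc(Br)cc3[C@@H]2CO)ccc1OCc1ccccc1
F0 | step 18 | none | none
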